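1. Lay the earlier runs beside the two new flasks, alpha and delta, before you reckon.

the same everywhere: catalyst 0.30 mM
- Sunday's: left-handed substrate 1 mM; right-handed substrate 1 mM; solid reagent 8 mM; temperature 49 °C; run made earlier
- Friday's: left-handed substrate 1.5 mM; right-handed substrate 1.5 mM; solid reagent 8 mM; temperature 57 °C; run made earlier
- Thursday's: left-handed substrate 2 mM; right-handed substrate 2 mM; solid reagent 12 mM; temperature 49 °C; run made earlier
- alpha: left-handed substrate 2.0 mM; right-handed substrate 2.0 mM; solid reagent 8.00 mM; temperature 45 °C; time 2.0 min
- delta: left-handed substrate 2.0 mM; right-handed substrate 2.0 mM; solid reagent 8.00 mM; temperature 60 °C; time 2.0 min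

| run | time / s | left-handed product / % | left-handed substrate / % |
|---|---|---|---|
| Sunday's | 12.0 | 0.7 | 48.6 |
| Sunday's | 25.0 | 3.2 | 46.4 |
| Sunday's | 40.0 | 6.4 | 43.9 |
| Sunday's | 50.0 | 9.3 | 41.6 |
| Sunday's | 60.0 | 10.4 | 40.1 |
| Sunday's | 80.0 | 15.5 | 36.2 |
| Friday's | 10.0 | 0.8 | 48.6 |
| Friday's | 15.0 | 1.6 | 48.9 |
| Friday's | 20.0 | 2.5 | 47.6 |
| Friday's | 40.0 | 5.6 | 43.9 |
| Thursday's | 10.0 | 0.9 | 48.9 |
| Thursday's | 20.0 | 2.0 | 48.1 |
| Thursday's | 40.0 | 7.1 | 43.7 |
| Thursday's | 80.0 | 13.6 | 37.4 |

(standard deviation of a reading: 0.5 percentage points)

* the best flask by amount of left-handed product, in percent of the left-handed substrate and right-handed substrate together charged; "all alike" if 1.5 percentage points covers them all (alpha / delta / all alike)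
* amount of left-handed product at the end, in percent of the left-handed substrate and right-handed substrate together charged, alpha
* amount of left-handed product at the end, in percent of the left-handed substrate and right-handed substrate together charged, delta

- catalyst is single-handed; left-handed substrate and right-handed substrate are mirror images of each other, charged as a racemate, each of them at the stated concentration
- given per volume of solution although it is solid: solid reagent
- at the start none of the solid reagent is in solution

2. Compare alpha with Thursday's run, which looks nearly the same: equal substrate and catalyst, 49 °C against 45 °C, 12 mM of solid reagent against 8.00 mM. Between its second and last readings Thursday's run gains 0.116 min⁻¹, the fraction of the whole charge turned into left-handed product per minute on the stretch after the early lag, which we call the clock.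

3. Sunday's run, at the same temperature with half the substrate and 8 mM of solid reagent, reads 0.134 min⁻¹, so across these two runs, which differ in both settings, the percentage climbs at a similar pace, the pattern called pseudo-first-order in substrate.

4. My own reckoning is that alpha should end above Thursday's last reading because it is read later, which gives 21.3%. For delta, take Friday's run at 57 °C: its clock of 0.0960 min⁻¹ gives 18.4%, uncertain by 1.9 percentage points. My gap between the two is 2.9 points, and with that uncertainty taken off it falls under the margin of 1.5 points, so I call them all alike.

5. The forecast says all alike, with 12.3% for alpha and 13.2% for delta, on the grounds that “The rate follows the solid loading, not substrate concentration”. Its figures lie near what you get with Thursday's last reading taken over, and mine stand higher for both flasks.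

6. The flasks give all alike: alpha 21.2%, delta 20.3%.

    partner + catalyst + left-handed substrate → catalyst + left-handed product (k = 25000 M⁻² s⁻¹, Ea = 13.0 kJ mol⁻¹)
    partner + catalyst + right-handed substrate → catalyst + right-handed product (k = 6800 M⁻² s⁻¹, Ea = 26.0 kJ mol⁻¹)
    left-handed substrate ⇌ right-handed substrate (k = 0.0160 s⁻¹, Ea = 81.0 kJ mol⁻¹)
    2 partner → self-condensation product (k = 3.80 M⁻¹ s⁻¹, Ea = 39.0 kJ mol⁻¹)
    partner → decomposed reagent (k = 0.0290 s⁻¹, Ea = 83.0 kJ mol⁻¹)
    solid reagent ⇌ partner, rate k6*(cs6 - [partner]) while solid is left; crystals form when [partner] > cs6 (solubility = 1.30 mM, k = 0.0420 s⁻¹)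
    (constants at 60 °C)

Alpha gained 0.110 min⁻¹ in its second minute, close to the clock of 0.116 min⁻¹, and at the end of that minute solid reagent still stood at 64.6% of its charge and partner at 0.869 mM. Carried on from delta's end, Friday's clock points to 77.9% at 8.0 min, but delta read then holds 42.7%, with its solid reagent at 0% and partner at 1.96 × 10⁻⁴ mM.

The data are simulated on assumed constants.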